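The rate constants of this flask were not needed for where it came to stand: a ratio of two, read from the plateau of the green run, served, if X was being lost to a side path as well as reacting with Z. The readings did not separate that loss from a back reaction.

- green: Z 0.20 M; X 1.5 equiv; the very flask that is asked about, followed so far
- flask: Z 0.20 M; X 1.50 equiv; time 25 h

green run (percent of the Z charged)

| time / h | G / % | Z / % |
|---|---|---|
| 0.833 | 26.7 | 74.0 |
| 1.33 | 33.6 | 67.2 |
| 2.00 | 36.6 | 64.0 |
| 3.00 | 39.4 | 59.7 |
| 4.00 | 42.2 | 60.2 |
| 6.00 | 42.8 | 58.9 |
| 10.0 | 39.6 | 60.3 |

(readings scatter by 1 percentage point)

- what was read earlier has a scatter of 1 percentage point, one standard deviation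
- the reaction counts as stopped when no species that holds the Z changes by six tenths of a point or more over the second half of the time

1. which holds at 25 h: what has brought the reaction to rest, or that it has not come to rest (X has run out first / forward and back rates have come level / all of Z has reacted / it is still moving)
2. G at 25 h, in percent of the Z charged

Both paths run in proportion to X, so X cancels from their ratio, and the X lost per Z reacted is w/z, with z the fraction of Z left. Summed down from the charge until X is gone, with e the equivalents of X and f the fraction turned to G:

e − f = −w · ln z, with w going inversely with the Z charged

Which numbers had to be good? Time did not: G read 39.4% at 3.00 h and 39.6% at 10.0 h, beside a scatter of 1 percentage point. The charge of X enters w and not the plateau reading. The plateau level does count, point for point on the answer. The last four G readings average 41.0%, while those of Z imply 40.2%. I kept the first for G at 25 h, which gives 2.07 for the waste number w, the X lost per Z reacted while Z stands at its charge; the second would give 2.13.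

The forecast said forward and back rates have come level, with G at 40.5%: “which is what reversible equilibrium looks like”.

The flask gave X has run out first, with G at 41.3%, so the forecast held on G and parted on the end: at 25.0 h X stood at 0% of its charge and Z at 58.7%.

    Z + X → G (k = 5.40 × 10⁻⁴ /M/s)
    X → Q (k = 2.20 × 10⁻⁴ /s)

At 0.649 h the path from X to Q used X 2.7 times as fast as the path from Z + X to G. Up to 25 h the path to Q took 1.09 equiv, and w with the Z left gives 1.10 equiv. A neighbour flask, charged with 0.80 M of Z, ended with G at 76.4% and Z at 23.6%; there w scales to 0.516, and G plus the X lost comes to 1.51 equiv of the 1.50 equiv charged.

The runs are simulated for substances that don't exist, and the scatter is random.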